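**Strategy**

Numbering the dienone ring C1 (C=O), C2 (propenyl), C3, C4 (quaternary C–OMe), C5 (=C–OMe), C6, the target is the di-O-methyl ether of a 4-hydroxycyclohex-5-ene-1,3-dione: C4–C5 is an α-hydroxy acid and C3–C2–C1–C6 a β-methoxy enone. The acid is locked as a cis-2-tert-butyl-1,3-dioxolan-4-one, a temporary ring whose acetal carbon stores the chirality. In one flask its enolate displaces methoxide at C3 (C3–C4, quaternary centre set anti to tert-butyl) and the methyl-ketone enolate is then acylated by the lactone carbonyl (C6–C5), an anionic [4+2] annulation that ejects the auxiliary as pivalaldehyde. Both liberated oxygens are methylated afterwards.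

Key step: step 6

Assumption (step 2): the facial sense of the hydrogenation is set by the ligand antipode; (S)-SunPhos is written as the one expected to give the (S)-acid, and (R)-SunPhos would be used without other change if the sense proves opposite.

**Route**

Step 1
Reactants: 1 3,4-dimethoxybenzaldehyde; 2 2-oxobutanoic acid
Product: 3 (3E)-4-(3,4-dimethoxyphenyl)-3-methyl-2-oxobut-3-enoic acid
Conditions: KOH, MeOH/H2O, 0 °C to rt; then aq. HCl
Reagents that add atoms: none
Why: Crossed aldol condensation of the non-enolizable aldehyde with the C3 methylene of the α-keto acid, followed by dehydration, should give the conjugated arylidene keto acid as its more stable (E)-isomer.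

Step 2
Reactants: 3 (3E)-4-(3,4-dimethoxyphenyl)-3-methyl-2-oxobut-3-enoic acid
Product: 4 (2S,3E)-4-(3,4-dimethoxyphenyl)-2-hydroxy-3-methylbut-3-enoic acid
Conditions: H2 (20 bar), [RuCl(benzene)((S)-SunPhos)]Cl (1 mol%), THF, 70 °C
Reagents that add atoms: none
Why: Catalytic asymmetric hydrogenation of a β,γ-unsaturated α-keto acid with a ruthenium–diphosphine complex should reduce the carboxyl-assisted ketone chemoselectively, the chiral diphosphine setting C2 and the trisubstituted styrene remaining untouched.

Step 3
Reactants: 4 (2S,3E)-4-(3,4-dimethoxyphenyl)-2-hydroxy-3-methylbut-3-enoic acid; 5 pivalaldehyde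
Product: 7 (2S,5S)-2-tert-butyl-5-[(1E)-1-(3,4-dimethoxyphenyl)prop-1-en-2-yl]-1,3-dioxolan-4-one, via bis(trimethylsilyl) derivative 6 (not isolated)
Conditions: Me3SiCl, Et3N, CH2Cl2, 0 °C; then t-BuCHO, Me3SiOTf (5 mol%), CH2Cl2, −78 °C
Reagents that add atoms: trimethylsilyl chloride, C[Si](C)(C)Cl (its silicon is carried by 6 only)
Why: Silyl-triflate-catalysed acetalization of the bis-silylated hydroxy acid at low temperature should give the cis-dioxolanone, the new acetal centre C2 being relayed from the untouched C5 centre (tert-butyl and alkenyl on the same face), without the protic acid that could ionize the electron-rich allylic alcohol.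

Step 4
Reactants: 8 (3E)-4-methoxybut-3-en-2-one
Product: 9 (3Z)-3-iodo-4-methoxybut-3-en-2-one
Conditions: I2, pyridine, CH2Cl2, 0 °C to rt
Reagents that add atoms: iodine, II
Why: Electrophilic α-iodination of the vinylogous ester at its nucleophilic α-carbon, with pyridine taking up the proton, should give the α-iodo enone; its alkene geometry is of no consequence because that carbon is re-hybridized in step 6.

Step 5
Reactants: 9 (3Z)-3-iodo-4-methoxybut-3-en-2-one; 10 2-[(1E)-prop-1-en-1-yl]-4,4,5,5-tetramethyl-1,3,2-dioxaborolane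
Product: 11 (3E,4E)-3-(methoxymethylidene)hex-4-en-2-one
Conditions: Pd(PPh3)4 (5 mol%), CsF, THF, 60 °C
Reagents that add atoms: none
Why: Suzuki–Miyaura coupling of the α-iodo enone with the (E)-alkenylboronate should proceed with retention at both alkenes, and anhydrous fluoride activation spares the hydrolysis-prone vinylogous ester.

Step 6
Reactants: 7 (2S,5S)-2-tert-butyl-5-[(1E)-1-(3,4-dimethoxyphenyl)prop-1-en-2-yl]-1,3-dioxolan-4-one; 11 (3E,4E)-3-(methoxymethylidene)hex-4-en-2-one
Product: 14 (4S)-4-[(1E)-1-(3,4-dimethoxyphenyl)prop-1-en-2-yl]-4-hydroxy-6-[(1E)-prop-1-en-1-yl]cyclohex-5-ene-1,3-dione, via lithium dienolate 12 (not isolated), via conjugate substitution product 13 (not isolated)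
Conditions: LiN(SiMe3)2 (1.05 equiv), THF, −78 °C; 11, −78 to −40 °C; LiN(SiMe3)2 (1.5 equiv), −78 to 0 °C; aq. HCl to pH 3
Reagents that add atoms: none
Why: Deprotonation of 7 gives the planar dienolate 12, whose α-carbon adds to C3 of the β-methoxy enone 11 and expels methoxide (addition–elimination) to give 13; the second charge of base forms the kinetic methyl-ketone enolate at C6, which attacks the dioxolanone carbonyl, and collapse of the tetrahedral intermediate opens the acetal, releases pivalaldehyde and leaves the stabilized enolate of 14. The closest known reaction type is the Michael–Claisen (Michael–Dieckmann) annulation to cyclohexane-1,3-diones, merged here with the self-regeneration-of-stereocentres use of a 1,3-dioxolan-4-one enolate. The six-membered ring closes by a 6-(enolendo)-exo-trig acyl substitution. The quaternary centre C4 is controlled by the acetal carbon C2 of 7: its tert-butyl group shields one face of the enolate, so the new C3–C4 bond takes the place of the former C5–H bond with net retention, which corresponds to the (S)-configuration of the target. The step needs α- rather than γ-attack of the dienolate, which the hindered benzylic γ-carbon and kinetic control should secure, and it needs the C2=C3 geometry with acetyl cis to C4. That geometry is expected from elimination through the lithium-bridged enolate and otherwise from equilibration of the alkene isomers by reversible re-addition of the liberated lithium methoxide, only the cis isomer being drained by the irreversible ring closure.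

Step 7
Reactants: 14 (4S)-4-[(1E)-1-(3,4-dimethoxyphenyl)prop-1-en-2-yl]-4-hydroxy-6-[(1E)-prop-1-en-1-yl]cyclohex-5-ene-1,3-dione
Product: 15 (4S)-4-[(1E)-1-(3,4-dimethoxyphenyl)prop-1-en-2-yl]-4-hydroxy-5-methoxy-2-[(1E)-prop-1-en-1-yl]cyclohexa-2,5-dien-1-one
Conditions: HC(OMe)3, MeOH, PPTS (10 mol%), rt
Reagents that add atoms: trimethyl orthoformate, COC(OC)OC
Why: Acid-catalysed enol etherification of a cyclic 1,3-dione is reversible, so the methoxy group should settle on C5 to give the cross-conjugated 2,5-dienone whose carbonyl is remote from the electron-withdrawing C4–O bond, in preference to the linearly conjugated 2,4-dienone isomer.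

Step 8
Reactants: 15 (4S)-4-[(1E)-1-(3,4-dimethoxyphenyl)prop-1-en-2-yl]-4-hydroxy-5-methoxy-2-[(1E)-prop-1-en-1-yl]cyclohexa-2,5-dien-1-one
Product: 16 (4S)-4-[(1E)-1-(3,4-dimethoxyphenyl)prop-1-en-2-yl]-4,5-dimethoxy-2-[(1E)-prop-1-en-1-yl]cyclohexa-2,5-dien-1-one
Conditions: NaH, MeI, THF/DMF, 0 °C
Reagents that add atoms: iodomethane, CI
Why: Williamson etherification of the tertiary alkoxide, the only acidic site left, should give the methyl ether without breaking any bond to C4, so the stereocentre is retained.

**Compound list**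

1 | 3,4-dimethoxybenzaldehyde | COc1ccc(C=O)cc1OC | starting material
2 | 2-oxobutanoic acid | CCC(=O)C(=O)O | starting material
3 | (3E)-4-(3,4-dimethoxyphenyl)-3-methyl-2-oxobut-3-enoic acid | COc1ccc(/C=C(\C)C(=O)C(=O)O)cc1OC | intermediate
4 | (2S,3E)-4-(3,4-dimethoxyphenyl)-2-hydroxy-3-methylbut-3-enoic acid | COc1ccc(/C=C(\C)[C@H](O)C(=O)O)cc1OC | intermediate
5 | pivalaldehyde (2,2-dimethylpropanal) | CC(C)(C)C=O | starting material
6 | trimethylsilyl (2S,3E)-4-(3,4-dimethoxyphenyl)-3-methyl-2-[(trimethylsilyl)oxy]but-3-enoate | COc1ccc(/C=C(\C)[C@H](O[Si](C)(C)C)C(=O)O[Si](C)(C)C)cc1OC | intermediate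
7 | (2S,5S)-2-tert-butyl-5-[(1E)-1-(3,4-dimethoxyphenyl)prop-1-en-2-yl]-1,3-dioxolan-4-one (cis) | COc1ccc(/C=C(\C)[C@@H]2O[C@H](C(C)(C)C)OC2=O)cc1OC | intermediate
8 | (3E)-4-methoxybut-3-en-2-one | CO/C=C/C(C)=O | starting material
9 | (3Z)-3-iodo-4-methoxybut-3-en-2-one | CO/C=C(\I)C(C)=O | intermediate
10 | 2-[(1E)-prop-1-en-1-yl]-4,4,5,5-tetramethyl-1,3,2-dioxaborolane | C/C=C/B1OC(C)(C)C(C)(C)O1 | starting material
11 | (3E,4E)-3-(methoxymethylidene)hex-4-en-2-one | C/C=C/C(=C\OC)C(C)=O | intermediate
12 | lithium (2S)-2-tert-butyl-5-[(1E)-1-(3,4-dimethoxyphenyl)prop-1-en-2-yl]-1,3-dioxol-4-olate | COc1ccc(/C=C(\C)C2=C(O[Li])O[C@@H](C(C)(C)C)O2)cc1OC | intermediate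
13 | (2S,5S)-5-[(1Z,3E)-2-acetylpenta-1,3-dien-1-yl]-2-tert-butyl-5-[(1E)-1-(3,4-dimethoxyphenyl)prop-1-en-2-yl]-1,3-dioxolan-4-one | COc1ccc(/C=C(\C)[C@]2(/C=C(/C=C/C)C(C)=O)O[C@H](C(C)(C)C)OC2=O)cc1OC | intermediate
14 | (4S)-4-[(1E)-1-(3,4-dimethoxyphenyl)prop-1-en-2-yl]-4-hydroxy-6-[(1E)-prop-1-en-1-yl]cyclohex-5-ene-1,3-dione | C/C=C/C1=C[C@](O)(/C(C)=C/c2ccc(OC)c(OC)c2)C(=O)CC1=O | intermediate
15 | (4S)-4-[(1E)-1-(3,4-dimethoxyphenyl)prop-1-en-2-yl]-4-hydroxy-5-methoxy-2-[(1E)-prop-1-en-1-yl]cyclohexa-2,5-dien-1-one | C/C=C/C1=C[C@](O)(/C(C)=C/c2ccc(OC)c(OC)c2)C(OC)=CC1=O | intermediate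
16 | (4S)-4-[(1E)-1-(3,4-dimethoxyphenyl)prop-1-en-2-yl]-4,5-dimethoxy-2-[(1E)-prop-1-en-1-yl]cyclohexa-2,5-dien-1-one | C/C=C/C1=C[C@](OC)(/C(C)=C/c2ccc(OC)c(OC)c2)C(OC)=CC1=O | target

**Step count**

Total: 8 steps. Longest linear sequence: 6 steps (1, 2, 3, 6, 7, 8); steps 4 and 5 build the second fragment.

**Steps most likely to fail**

Step 6. The conjugate substitution may leave the alkene with the acetyl group trans to C4, which cannot cyclize, or the enolate may decay or transfer a proton before it adds. The fallback separates the two bond formations and closes the ring under equilibrating conditions. It sets out from 13, obtained by running only the first stage and quenching at −40 °C. NaOMe in MeOH at rt would open the dioxolanone to methyl (2S,3Z,5E)-4-acetyl-2-[(1E)-1-(3,4-dimethoxyphenyl)prop-1-en-2-yl]-2-hydroxyhepta-3,5-dienoate F1. The same methoxide should interconvert the alkene isomers by reversible conjugate addition and effect the Dieckmann closure of the cis isomer, driven by deprotonation of the dione. The route is rejoined at 14.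

Step 7. Enol etherification may stop at, or equilibrate toward, the isomer methylated on the C1 oxygen, and the acid may ionize the tertiary allylic alcohol. The fallback fixes the regiochemistry by blocking instead of equilibration. Setting out from 14, i-Pr3SiOTf and 2,6-lutidine at −78 °C should silylate the less hindered enol oxygen at C1, remote from the quaternary carbon, to give (6S)-6-[(1E)-1-(3,4-dimethoxyphenyl)prop-1-en-2-yl]-6-hydroxy-4-[(1E)-prop-1-en-1-yl]-3-[(triisopropylsilyl)oxy]cyclohexa-2,4-dien-1-one F2. Me3OBF4 with 2,6-di-tert-butylpyridine would then methylate the carbonyl oxygen at C5 of this vinylogous silyl ester. Fluoride work-up removes silicon from the resulting 1-silyloxy-3-methoxy cation and returns the route at 15.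

Step 2. The hydrogenation may give insufficient enantiomeric purity, or the allylic hydroxy acid may isomerize or be over-reduced. The fallback replaces asymmetric catalysis by resolution. Setting out from 3, NaBH4 in aqueous NaHCO3/MeOH at 0 °C would give racemic (3E)-4-(3,4-dimethoxyphenyl)-2-hydroxy-3-methylbut-3-enoic acid F3. Crystallization with 1-phenylethylamine (enantiomer chosen so that its salt with the (S)-acid is the less soluble one) should give the salt 1-phenylethanaminium (2S,3E)-4-(3,4-dimethoxyphenyl)-2-hydroxy-3-methylbut-3-enoate F4. Acidification with aq. HCl returns the route at 4.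

**Further compounds**

F1 | step 6 | methyl (2S,3Z,5E)-4-acetyl-2-[(1E)-1-(3,4-dimethoxyphenyl)prop-1-en-2-yl]-2-hydroxyhepta-3,5-dienoate | COC(=O)[C@](O)(/C=C(/C=C/C)C(C)=O)/C(C)=C/c1ccc(OC)c(OC)c1
F2 | step 7 | (6S)-6-[(1E)-1-(3,4-dimethoxyphenyl)prop-1-en-2-yl]-6-hydroxy-4-[(1E)-prop-1-en-1-yl]-3-[(triisopropylsilyl)oxy]cyclohexa-2,4-dien-1-one | C/C=C/C1=C[C@](O)(/C(C)=C/c2ccc(OC)c(OC)c2)C(=O)C=C1O[Si](C(C)C)(C(C)C)C(C)C
F3 | step 2 | (3E)-4-(3,4-dimethoxyphenyl)-2-hydroxy-3-methylbut-3-enoic acid (racemate) | COc1ccc(/C=C(\C)C(O)C(=O)O)cc1OC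
F4 | step 2 | 1-phenylethanaminium (2S,3E)-4-(3,4-dimethoxyphenyl)-2-hydroxy-3-methylbut-3-enoate (the SMILES omits the configuration of the amine) | CC([NH3+])c1ccccc1.COc1ccc(/C=C(\C)[C@H](O)C(=O)[O-])cc1OC
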